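Every set-up holds the same amounts: [starting material] 45 mM, [second substrate] 45.0 mM, [free catalyst] 1.1 mM and [protic impurity] 0.900 mM, the smallest charge. What differs is the way these amounts meet.

| setting | spring | midnight | autumn | dusk | grey | violet | teal | blue |
|---|---|---|---|---|---|---|---|---|
| starting material | 45 mM | 22 mM | 90 mM | 45 mM | 45 mM | 45 mM | 45 mM (fed, over 9.60 min) | 45 mM |
| second substrate | 45 mM | 45 mM | 45 mM | 45 mM | 45.0 mM | 45.0 mM | 45.0 mM | 45.0 mM (fed, over 9.60 min) |
| protic impurity | 0.90 mM | 0.90 mM | 0.90 mM | 0.90 mM | 0.900 mM | 0.900 mM | 0.900 mM | 0.900 mM |
| free catalyst | 1.1 mM | 1.1 mM | 1.1 mM | 2.2 mM | 1.1 mM | 1.1 mM | 1.1 mM | 1.1 mM |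
| remark | run made earlier | run made earlier | run made earlier | run made earlier | everything together in a closed stirred flask, run for 12 min | one stirred flow tank at steady state, fed with the mixture as stated, mean residence time 12 min | a stirred flask in which starting material is dosed at a steady rate over 9.60 min without added volume, worked up at 12 min | all but second substrate at the start; second substrate goes in evenly over 9.60 min, the run ends at 12 min |
| time |  |  |  |  | 12 min |  | 12 min | 12 min |

- spring (time / min: target / %, uncatalysed product / %): 0.833: 2, 0; 2.50: 9, 0; 5.00: 12, 0; 8.00: 21, 0
- midnight (time / min: target / %, uncatalysed product / %): 2.00: 4, 0; 5.00: 14, 0; 10.0: 28, 3; 15.0: 38, 4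
- autumn (time / min: target / %, uncatalysed product / %): 4.00: 11, 0; 8.00: 19, 0; 10.0: 20, 3; 15.0: 31, 2
- dusk (time / min: target / %, uncatalysed product / %): 4.00: 23, 1; 8.00: 41, 1; 10.0: 44, 2; 15.0: 63, 3

(each reading ± 2 percentage points)

- the set-up with the highest share of target in all that became target or uncatalysed product, at the outlet or at the end ("none" if the first two lie within 2 percentage points) (grey / violet / teal / blue / none)
- share of target in all that became target or uncatalysed product, at the outlet or at the end, grey
- share of target in all that became target or uncatalysed product, at the outlet or at the end, violet
- share of target in all that became target or uncatalysed product, at the outlet or at the end, teal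
- share of target in all that became target or uncatalysed product, at the outlet or at the end, blue

- the stated concentrations are those of everything mixed, before any reaction; amounts are the same in each set-up
- the feed brings no volume worth counting
- the earlier runs were made in a closed, stirred flask

Two chemists dispute what the vessel does to the share of target. The first holds that second substrate is a partner in making target, so a flask short of it should lose share. The second holds that target and uncatalysed product form side by side, each first order in starting material, so [starting material] cancels from their ratio and the vessel should matter little.

The second chemist reckons that ratio from the readings. She sets dusk apart, since it has twice the free catalyst, and adds up the other three runs. Target sums to 209% and uncatalysed product to 12.0%. Their quotient is the split, target made per uncatalysed product made, a selectivity factor: 17.4. It is a rough reading: the last uncatalysed reading of midnight is 4%, with a scatter of 2 percentage points. On her view it means a share of 94.6% in all four set-ups.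

The first chemist answers with a balance. In autumn, second substrate is the limiting reagent on his view, and the last target reading would leave 17.1 mM of it. She replies that the split of autumn, 16.2, is not lower than that of midnight, 12.0.

The forecast is his: 92% for grey, 91.5% for violet, 92.8% for teal and 87.5% for blue, with best none. It reckons second substrate starved early in blue, and of the top two it says “Teal and grey lie within 2 points, so none”.

The simulation gives 95.1%, 95.1%, 95.3% and 95.9% in that order, with best none.

    starting material + free catalyst ⇌ catalyst intermediate A (K = 22.0 M⁻¹, k = 9.90 M⁻¹ s⁻¹)
    catalyst intermediate A → free catalyst + target (k = 0.0710 s⁻¹)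
    second substrate + free catalyst ⇌ catalyst intermediate B (K = 63.0 M⁻¹, k = 2.90 M⁻¹ s⁻¹)
    catalyst intermediate B → free catalyst + second product (k = 0.0550 s⁻¹)
    starting material + protic impurity → quenched substrate (k = 38.0 M⁻¹ s⁻¹)
    free catalyst ⇌ dormant form (K = 10.0, k = 8.10 × 10⁻⁴ s⁻¹)
    starting material → uncatalysed product (k = 2.50 × 10⁻⁵ s⁻¹)

Blue stands 8.4 points above the forecast, while grey, with second substrate present from the start, stands 3.1 points above it, within the tolerance: there the first chemist's number held. With the step from second substrate and free catalyst to catalyst intermediate B struck out both ways, violet rises to 96.6%. The split 17.4, put on blue's 32.8% of target, gives 1.89% of uncatalysed product against the 1.39% that blue holds. Left for 120 min, blue gives 94.3%, against the split's 94.6%.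

(The readings were computed with made-up constants; noise was put on by code.)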